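1. X rose by the ratio 1.45 from epsilon to zeta, yet J with its D at 2.50 min moved by the ratio 0.996. So I took the uptake of E as the rate-limiting step.

| setting | epsilon | zeta | flask |
|---|---|---|---|
| Q | 43 mM | 43 mM | 43 mM |
| E | 8.1 mM (held) | 8.1 mM (held) | 8.1 mM (held) |
| X | 11 mol% | 16 mol% | 11 mol% |
| remark | the very flask that is asked about, followed so far | run made earlier |  |
| time |  |  | 6.0 min |

| run | time / min | J / % | D / % |
|---|---|---|---|
| epsilon | 0.333 | 6.1 | 0.4 |
| epsilon | 0.667 | 13.0 | 0.1 |
| epsilon | 1.00 | 19.5 | 0.3 |
| epsilon | 1.33 | 26.6 | 0.7 |
| epsilon | 1.50 | 30.0 | 0.6 |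
| epsilon | 2.00 | 39.8 | 1.1 |
| epsilon | 2.50 | 49.7 | 1.6 |
| zeta | 0.200 | 3.8 | 0 |
| zeta | 0.333 | 6.7 | 0.3 |
| zeta | 0.417 | 8.4 | 0.4 |
| zeta | 0.667 | 13.7 | 0 |
| zeta | 1.00 | 20.1 | 0.6 |
| zeta | 1.50 | 29.9 | 1.8 |
| zeta | 2.50 | 49.5 | 2.6 |

(each reading ± 0.3 percentage points)

- amount of J and D together at 6.0 min, in percent of the Q charged
- concentration of Z in solution at 3.0 min, in percent of saturation
- the change that raises the amount of J and D together at 6.0 min, in percent of the Q charged most ("none" if none brings more than 2 percentage points) (blue / teal / violet / none)
- amount of J and D together at 6.0 min, in percent of the Q charged, after teal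

- blue: doubling the amount of X, all else as stated
- teal: doubling the transfer coefficient of E, all else as stated
- violet: doubling the saturation concentration of E, all else as stated

2. The epsilon readings ran straight, so I worked with the fraction of Q left, f, and defined the emptying time as the time the held uptake needs to take the whole charge of Q: 5.03 min.

3. On that line f at 3.0 min was 40.4%, but at 6.0 min it fell below zero, which is impossible. This was the weak link.

4. I reforged it with a half-speed fraction, K, the f at which speed has dropped to half. Z is made in proportion to its room below saturation and used in proportion to f times Z, so speed goes as f/(f+K), which integrates to 1 − f + K·ln(1/f) = t/τ.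

5. Two readings differ by about 0.854%, and no gain showed from the extra X, so K came to about 2.73%. That put Z at 3.0 min near 6.34% of saturation.

6. D already held 14.5% of the catalyst at 2.50 min and was rising, so for the tail I took K as 5.46%. The first turn gave 2.93% left and the second 1.71%.

7. I committed to 98.3%. On my reckoning the Q still unturned was 1.71%, less than the 2 percentage points bar, so I chose none and expected teal to land close to my figure.

8. The forecast gave 96.5%, 13%, violet and 99.3%, holding that “Violet speeds both transfer and the kinetic step”.

9. The flask gave 97.0% at 6.0 min, with 0.86% of its Q left, less than my 1.71%; Z at 3.0 min stood at 4.98% of saturation, the answer on the changes was none, and teal gave 97.4%.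

    X + J ⇌ D (K = 36.0 /M, k = 9.00 /M/min)
    Q + Z + X → X + J (k = 3.50 × 10⁵ /M²/min)
    E ⇌ Z, rate k3*(csat - [Z]) (kL = 1.10 /min)
    X + J → L (k = 2.40 /M/min)

10. With 110 mM of Q and the loading held, the emptying time stretches with the charge to 12.9 min, so the line leaves 53.5% at 6.0 min. That flask held 52%.

The readings stem from a simulated flask for substances that don't exist, noise included.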